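## Retrosynthetic overview
1. The acrylic acid comes from Markovnikov hydroxycarbonylation of a 7α-ethynyl group. The C9 ester comes from the 9α-alcohol and (R)-3-methylpentanoic acid.
2. 9α-OH, 4α-OH and the 7α-alkynyl group come from equatorial hydride delivery, α-face radical hydration of a C3=C4 alkene, and axial conjugate alkynylation of a trans-fused dienone.
3. The dienone (ring B as a cyclohexenone) comes from a one-carbon ring expansion with desaturation of a trans-hydrindenone. C7 shifts from C9 to the diazo carbon, which becomes C8. This is the key step.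
4. The trans-hydrindenone comes from ring-closing metathesis (ring A) of a 2,2,3-trisubstituted cyclopentanone, made from 2-methylcyclopentenone, isopropenyl Grignard reagent and 4-iodobut-1-ene.
5. Ring order: the five-membered precursor of ring B is bought, ring A is closed by metathesis, and ring B is made by expansion from five to six atoms.

Assumption: (R)-3-methylpentanoic acid is bought as the single enantiomer; positions use eudesmane numbering (C10 quaternary carbon with the angular methyl, C5 ring-fusion CH, C4 carbinol carbon, C7 carbon with the C3 side chain, C9 acyloxy carbon), β is the face of the angular methyl and α the opposite face.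

## Route

Step 1
Reactants: 1 2-methylcyclopent-2-en-1-one; 2 isopropenylmagnesium bromide; 3 4-iodobut-1-ene
Product: 5 (2S,3S)-2-(but-3-en-1-yl)-2-methyl-3-(prop-1-en-2-yl)cyclopentan-1-one, via magnesium enolate 4 (not isolated)
Conditions: Cu(OTf)2 (3 mol %), tert-leucinol-derived hydroxyalkyl imidazolinium PF6 salt (NHC precursor, 4 mol %, antipode that gives 3S), 2 (1.2 equiv), Et2O, −30 °C; then 3 (3 equiv), DMPU, −30 °C → rt
Reagents that add atoms: none
Why: Tandem copper–NHC-catalysed asymmetric conjugate addition and enolate alkylation, in which the catalyst sets C5 (3S) and SN2 alkylation of the tetrasubstituted enolate 4 occurs anti to the new isopropenyl group, fixing the quaternary C10 (2S) with methyl cis and butenyl trans to isopropenyl.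

Step 2
Reactants: 5 (2S,3S)-2-(but-3-en-1-yl)-2-methyl-3-(prop-1-en-2-yl)cyclopentan-1-one
Product: 6 (3aS,7aS)-4,7a-dimethyl-2,3,3a,6,7,7a-hexahydro-1H-inden-1-one
Conditions: Hoveyda–Grubbs second-generation catalyst (3 mol %), CH2Cl2 (5 mM), 40 °C
Reagents that add atoms: none
Why: Ring-closing metathesis joins the monosubstituted and the 1,1-disubstituted alkene into the trisubstituted C3=C4 alkene of ring A with loss of ethene, and because the two chains are already trans on the cyclopentanone the ring fusion is trans and no stereocentre changes.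

Step 3
Reactants: 6 (3aS,7aS)-4,7a-dimethyl-2,3,3a,6,7,7a-hexahydro-1H-inden-1-one; 7 (trimethylsilyl)diazomethane
Product: 10 (4aS,8aS)-5,8a-dimethyl-4a,7,8,8a-tetrahydronaphthalen-1(4H)-one, via β-keto silane 8 (not isolated), via enol silane 9 (not isolated)
Conditions: 7 (1.3 equiv), Sc(OTf)3 (10 mol %), toluene, 0 °C → rt; then Pd(OAc)2 (1.05 equiv), MeCN, rt
Reagents that add atoms: none
Why: Proposed new method: a one-flask homologative desaturation in which Sc(OTf)3 activates the hindered C9 carbonyl and 7 adds from the α face, and in the diazonium betaine the C7–C9 bond rather than the quaternary C10–C9 bond lies antiperiplanar to N2 in the rotamer that keeps SiMe3 away from C10, so C7 makes the 1,2-shift to the diazo carbon (new C8) with loss of N2 and enlarges the five-membered ring to ring B; 1,3-Brook shift of 8 gives 9, which cannot take a second insertion and can only be the C8=C9 isomer because C10 is quaternary, and divalent palladium then forms the oxa-π-allyl enolate and eliminates the C7 hydride to give the enone and zerovalent palladium; the closest known reactions are the Lewis-acid-catalysed TMSCHN2 ring expansion of cyclobutanones and unhindered cycloalkanones (Tiffeneau–Demjanov type) and the Saegusa–Ito oxidation, neither shown on an α-quaternary trans-hydrindan-1-one nor merged into one operation; no stereocentre is made and C5 and C10 are untouched.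

Step 4
Reactants: 10 (4aS,8aS)-5,8a-dimethyl-4a,7,8,8a-tetrahydronaphthalen-1(4H)-one; 11 ethynyltrimethylsilane
Product: 15 (3R,4aS,8aS)-5,8a-dimethyl-3-[(trimethylsilyl)ethynyl]-3,4,4a,7,8,8a-hexahydronaphthalen-1(2H)-one, via lithium acetylide 12 (not isolated), via alkynylalane 13 (not isolated), via aluminium enolate 14 (not isolated)
Conditions: 11, n-BuLi, Et2O, 0 °C; Me2AlCl, 0 °C; then Ni(acac)2 (10 mol %), i-Bu2AlH (10 mol %), 10, Et2O, −5 °C; aq. KH2PO4
Reagents that add atoms: none
Why: Nickel-catalysed conjugate addition of an alkynylalane to a cyclic s-trans enone, in which zerovalent nickel made from Ni(acac)2 and i-Bu2AlH relays the alkynyl group to C7 along the stereoelectronically preferred axial (antiparallel) path on the α face, trans to the C5–C4 bond and opposite to the angular methyl, which sets 7R with the alkynyl group axial.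

Step 5
Reactants: 15 (3R,4aS,8aS)-5,8a-dimethyl-3-[(trimethylsilyl)ethynyl]-3,4,4a,7,8,8a-hexahydronaphthalen-1(2H)-one
Product: 17 (3R,4aR,5R,8aS)-5-hydroxy-5,8a-dimethyl-3-[(trimethylsilyl)ethynyl]octahydronaphthalen-1(2H)-one, via tertiary hydroperoxide 16 (not isolated)
Conditions: Mn(dpm)3 (10 mol %), PhSiH3 (2 equiv), O2 (1 atm), i-PrOH–CH2Cl2, 0 °C; then PPh3, rt
Reagents that add atoms: dioxygen, O=O
Why: Mukaiyama hydration (metal-hydride hydrogen-atom transfer) delivers H to C3 of the only electron-rich alkene (the silyl-capped alkyne and the hindered ketone stay inert), the tertiary C4 radical takes up O2 from the α (equatorial) side because the β (axial) path is closed by the syn-axial angular methyl, and PPh3 reduces 16, which sets 4R with OH equatorial and methyl axial.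

Step 6
Reactants: 17 (3R,4aR,5R,8aS)-5-hydroxy-5,8a-dimethyl-3-[(trimethylsilyl)ethynyl]octahydronaphthalen-1(2H)-one
Product: 19 (1R,3R,4aR,5R,8aS)-3-ethynyl-5,8a-dimethyldecahydronaphthalene-1,5-diol, via silylalkynyl diol 18 (not isolated)
Conditions: LiBH(s-Bu)3 (2.5 equiv), THF, −78 → −20 °C; then NaOH, H2O2, MeOH–H2O, 0 °C → rt
Reagents that add atoms: none
Why: Diastereoselective ketone reduction with a bulky trialkylborohydride, in which the axial α path to C9 is closed by the axial alkynyl group at C7 and by H-5, so hydride arrives equatorially from the β side (as with 4,4-dimethyl-3-oxo triterpenoids) and gives the axial 9α-alcohol (9R), while hydroxide in the oxidative work-up cleaves the C(sp)–Si bond.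

Step 7
Reactants: 19 (1R,3R,4aR,5R,8aS)-3-ethynyl-5,8a-dimethyldecahydronaphthalene-1,5-diol; 20 (R)-3-methylpentanoic acid
Product: 22 (1R,3R,4aR,5R,8aS)-3-ethynyl-5-hydroxy-5,8a-dimethyldecahydronaphthalen-1-yl (3R)-3-methylpentanoate, via mixed anhydride 21 (not isolated)
Conditions: 20, 2,4,6-Cl3C6H2COCl, Et3N, toluene, rt; then 19, DMAP, 60 °C
Reagents that add atoms: none
Why: Yamaguchi esterification, in which DMAP transfers the aliphatic acyl group of 21 to the secondary 9α-OH much faster than to the tertiary C4–OH, and since no C–O bond at carbon is broken, C9 and the stereocentre brought in by 20 are retained.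

Step 8
Reactants: 22 (1R,3R,4aR,5R,8aS)-3-ethynyl-5-hydroxy-5,8a-dimethyldecahydronaphthalen-1-yl (3R)-3-methylpentanoate
Product: 23 2-[(2R,4R,4aS,8R,8aR)-8-hydroxy-4a,8-dimethyl-4-{[(3R)-3-methylpentanoyl]oxy}decahydronaphthalen-2-yl]prop-2-enoic acid (target)
Conditions: Pd(OAc)2 (2 mol %), 2-PyPPh2 (8 mol %), MsOH (8 mol %), CO (10 bar), H2O (10 equiv), THF, 50 °C
Reagents that add atoms: carbon monoxide, [C-]#[O+]; water, O
Why: Palladium-catalysed Markovnikov hydroxycarbonylation of a terminal alkyne with the pyridylphosphine proton-relay catalyst places palladium on the internal carbon C11, and CO insertion followed by hydrolysis gives the 2-substituted acrylic acid directly, while the ester, the tertiary alcohol and all stereocentres stay untouched under the buffered, mildly acidic conditions.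

## Compound list
1 | 2-methylcyclopent-2-en-1-one | CC1=CCCC1=O | starting material
2 | isopropenylmagnesium bromide | CC(=C)[Mg]Br | starting material
3 | 4-iodobut-1-ene | C=CCCI | starting material
4 | bromomagnesium (3S)-2-methyl-3-(prop-1-en-2-yl)cyclopent-1-en-1-olate | C1C[C@@H](C(C)=C)C(C)=C1O[Mg]Br | intermediate
5 | (2S,3S)-2-(but-3-en-1-yl)-2-methyl-3-(prop-1-en-2-yl)cyclopentan-1-one | C1C[C@@H](C(C)=C)[C@](C)(CCC=C)C1=O | intermediate
6 | (3aS,7aS)-4,7a-dimethyl-2,3,3a,6,7,7a-hexahydro-1H-inden-1-one (trans-fused) | C1C[C@@H]2[C@](C)(CCC=C2C)C1=O | intermediate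
7 | (trimethylsilyl)diazomethane | C[Si](C)(C)C=[N+]=[N-] | starting material
8 | (4aS,8aS)-5,8a-dimethyl-2-(trimethylsilyl)-3,4,4a,7,8,8a-hexahydronaphthalen-1(2H)-one (C2 epimers) | C1C[C@@H]2[C@](C)(CCC=C2C)C(=O)C1[Si](C)(C)C | intermediate
9 | {[(4aS,8aS)-5,8a-dimethyl-3,4,4a,7,8,8a-hexahydronaphthalen-1-yl]oxy}trimethylsilane | C1C[C@@H]2[C@](C)(CCC=C2C)C(O[Si](C)(C)C)=C1 | intermediate
10 | (4aS,8aS)-5,8a-dimethyl-4a,7,8,8a-tetrahydronaphthalen-1(4H)-one (trans-fused 3,7-dien-9-one) | C=1C[C@@H]2[C@](C)(CCC=C2C)C(=O)C=1 | intermediate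
11 | ethynyltrimethylsilane | C#C[Si](C)(C)C | starting material
12 | lithium (trimethylsilyl)acetylide | [Li]C#C[Si](C)(C)C | intermediate
13 | dimethyl[(trimethylsilyl)ethynyl]aluminium | C[Al](C)C#C[Si](C)(C)C | intermediate
14 | dimethylaluminium C8=C9 enolate of 15 | C[Si](C)(C)C#C[C@@H]1C[C@@H]2[C@](C)(CCC=C2C)C(O[Al](C)C)=C1 | intermediate
15 | (3R,4aS,8aS)-5,8a-dimethyl-3-[(trimethylsilyl)ethynyl]-3,4,4a,7,8,8a-hexahydronaphthalen-1(2H)-one (alkynyl axial, α) | C[Si](C)(C)C#C[C@@H]1C[C@@H]2[C@](C)(CCC=C2C)C(=O)C1 | intermediate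
16 | (3R,4aR,5R,8aS)-5-hydroperoxy-5,8a-dimethyl-3-[(trimethylsilyl)ethynyl]octahydronaphthalen-1(2H)-one | C[Si](C)(C)C#C[C@@H]1C[C@@H]2[C@](C)(CCC[C@@]2(C)OO)C(=O)C1 | intermediate
17 | (3R,4aR,5R,8aS)-5-hydroxy-5,8a-dimethyl-3-[(trimethylsilyl)ethynyl]octahydronaphthalen-1(2H)-one | C[Si](C)(C)C#C[C@@H]1C[C@@H]2[C@](C)(CCC[C@@]2(C)O)C(=O)C1 | intermediate
18 | (1R,3R,4aR,5R,8aS)-5,8a-dimethyl-3-[(trimethylsilyl)ethynyl]decahydronaphthalene-1,5-diol | C[Si](C)(C)C#C[C@@H]1C[C@@H]2[C@](C)(CCC[C@@]2(C)O)[C@H](O)C1 | intermediate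
19 | (1R,3R,4aR,5R,8aS)-3-ethynyl-5,8a-dimethyldecahydronaphthalene-1,5-diol | C#C[C@@H]1C[C@@H]2[C@](C)(CCC[C@@]2(C)O)[C@H](O)C1 | intermediate
20 | (R)-3-methylpentanoic acid | OC(=O)C[C@H](C)CC | starting material
21 | (3R)-3-methylpentanoic 2,4,6-trichlorobenzoic anhydride | O=C(C[C@H](C)CC)OC(=O)c1c(Cl)cc(Cl)cc1Cl | intermediate
22 | (1R,3R,4aR,5R,8aS)-3-ethynyl-5-hydroxy-5,8a-dimethyldecahydronaphthalen-1-yl (3R)-3-methylpentanoate | C#C[C@@H]1C[C@@H]2[C@](C)(CCC[C@@]2(C)O)[C@H](OC(=O)C[C@H](C)CC)C1 | intermediate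
23 | 2-[(2R,4R,4aS,8R,8aR)-8-hydroxy-4a,8-dimethyl-4-{[(3R)-3-methylpentanoyl]oxy}decahydronaphthalen-2-yl]prop-2-enoic acid | C=C(C(=O)O)[C@@H]1C[C@@H]2[C@](C)(CCC[C@@]2(C)O)[C@H](OC(=O)C[C@H](C)CC)C1 | target

## Step count and risks
Total step count: 8. Longest linear sequence: 8 (1 → 23). Compounds 2, 3, 7, 11 and 20 enter as bought.

**Step 3 (the new step).**
- Possible failures: no addition of 7 to the neopentyl-type ketone, partial migration of C10, or loss of the enol silane before the palladium stage.
- The fallback is the known cyclopropanation and oxidative-cleavage ring expansion. It sets out from 6 and comes back at 10.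
- Compound 6 is treated with TMSOTf and Et3N in CH2Cl2 at 0 °C to give the trimethylsilyl enol ether F1.
- Et2Zn and CH2I2 (1.1 equiv) add methylene to the electron-rich enol ether from the α face before the trisubstituted alkene reacts. This gives the siloxycyclopropane F2.
- FeCl3 (2.2 equiv) in DMF cleaves the internal C7–C9 bond by way of the cyclopropyloxy radical and gives the ring-enlarged β-chloro ketone F3.
- NaOAc in refluxing MeOH eliminates HCl from F3 to give 10.

**Step 1.**
- Possible failures: slow SN2 of the magnesium enolate with an unactivated iodide (elimination to butadiene, proton exchange with the product), or competing 1,2-addition.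
- The fallback is the known silyl enol ether relay. It sets out from 4 and comes back at 5.
- The conjugate addition is quenched with TMSCl, and the trimethylsilyl enol ether F4 is isolated.
- MeLi in THF at 0 °C releases the regiodefined lithium enolate F5.
- F5 is alkylated with 3 in THF–HMPA, again anti to the isopropenyl group, to give 5.

**Step 8.**
- Possible failures: the crowded axial alkyne may erode branched selectivity, and warm acid may dehydrate C4–OH or let the new acid displace the C9 ester as a bridged lactone.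
- The fallback separates regiocontrol from carbonylation. It sets out from 22 and comes back at 23.
- [Cp*Ru(MeCN)3]PF6 (2 mol %) and Et3SiH in CH2Cl2 give the 1,1-disubstituted α-vinylsilane F6.
- NIS and 2,6-lutidine in hexafluoroisopropanol convert F6 into the 2-iodoalkene F7.
- Pd(PPh3)4, CO (1 atm), H2O and Et3N in DMF at 45 °C give 23 under basic conditions.

## Further compounds
F1 | step 3 | {[(3aS,7aS)-4,7a-dimethyl-3a,6,7,7a-tetrahydro-3H-inden-1-yl]oxy}trimethylsilane | C=1C[C@@H]2[C@](C)(CCC=C2C)C=1O[Si](C)(C)C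
F2 | step 3 | siloxycyclopropane from F1, new CH2 (C8) fused on the α face across C7–C9, OSiMe3 on C9 | C1[C@@H]2C[C@@H]3[C@](C)(CCC=C3C)[C@]12O[Si](C)(C)C
F3 | step 3 | (4aS,8aS)-3-chloro-5,8a-dimethyl-3,4,4a,7,8,8a-hexahydronaphthalen-1(2H)-one (C3 epimers) | ClC1C[C@@H]2[C@](C)(CCC=C2C)C(=O)C1
F4 | step 1 | trimethyl{[(3S)-2-methyl-3-(prop-1-en-2-yl)cyclopent-1-en-1-yl]oxy}silane | C1C[C@@H](C(C)=C)C(C)=C1O[Si](C)(C)C
F5 | step 1 | lithium (3S)-2-methyl-3-(prop-1-en-2-yl)cyclopent-1-en-1-olate | C1C[C@@H](C(C)=C)C(C)=C1O[Li]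
F6 | step 8 | (1R,3R,4aR,5R,8aS)-5-hydroxy-5,8a-dimethyl-3-[1-(triethylsilyl)ethenyl]decahydronaphthalen-1-yl (3R)-3-methylpentanoate | C=C([Si](CC)(CC)CC)[C@@H]1C[C@@H]2[C@](C)(CCC[C@@]2(C)O)[C@H](OC(=O)C[C@H](C)CC)C1
F7 | step 8 | (1R,3R,4aR,5R,8aS)-5-hydroxy-3-(1-iodoethenyl)-5,8a-dimethyldecahydronaphthalen-1-yl (3R)-3-methylpentanoate | C=C(I)[C@@H]1C[C@@H]2[C@](C)(CCC[C@@]2(C)O)[C@H](OC(=O)C[C@H](C)CC)C1
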